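**Retr osynthetic overview**

- The target is two trans-fused 2,2-dimethyloxepan-3-one/cyclohexane bicycles joined by a CH2CH2 bridge. Both oxepanones are unveiled last from silyl-protected oxepanols, and the exocyclic methylene comes from a ring ketone by Wittig reaction.
- Enabling feature: in the methylenecyclohexane ring, the CH that carries the bridge lies between the methylene-bearing carbon (a latent C=O) and the quaternary C–CH3 ring-fusion carbon. This is a 2-alkylcyclohexanone, that is, an oxepane-fused cyclopentanone (C=O next to the quaternary carbon) plus one inserted carbon.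
- Key disconnection: that ring CH is removed together with the whole right half. Forward, a right-half 1,1-dibromide inserts its carbon into the C(=O)–C(quaternary) bond of the cyclopentanone (β-oxido carbenoid ring enlargement), which joins the halves and makes the six-membered ring in one operation.
- The right carbocycle (C–OH next to its quaternary carbon, then CH–CH3) is the same cyclopentanone homologated on its CH2 side, so both halves come from one building block.
- Ring order: oxepane and cyclopentane together (epoxide-opening oxa-/carbacyclization of a diepoxy propargylsilane made from geranyl bromide); right cyclohexane by CH2 insertion; left cyclohexane last, by the key insertion.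

Key step: step 15

Assumption: the L-fructose-derived enantiomer of the Shi ketone is taken as purchasable and as giving the (S)-configured epoxides (mirror image of the D-fructose series); in the allene ozonolysis the central carbon is counted as CO2.

**Route**

Step 1
Reactants: 1 geranyl bromide, (2E)-1-bromo-3,7-dimethylocta-2,6-diene; 2 trimethyl(prop-1-yn-1-yl)silane
Product: 5 (5E)-6,10-dimethylundeca-5,9-dien-1-yne, via lithiated silylpropyne 3 (not isolated), via silylated enyne 4 (not isolated)
Conditions: 2, n-BuLi, THF, −78 → −20 °C; 1, −78 → 23 °C; then K2CO3, MeOH, 23 °C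
Reagents that add atoms: none
Why: Propargylic lithiation of 2 and SN2 alkylation by the allylic bromide should build the 1,5-enyne with the (E)-alkene untouched, and methanolysis removes the alkynyl silyl group in the same flask (propargyl anion alkylation, protodesilylation).

Step 2
Reactants: 5 (5E)-6,10-dimethylundeca-5,9-dien-1-yne
Product: 7 [(6E)-7,11-dimethyldodeca-6,10-dien-2-yn-1-yl]trimethylsilane, via lithium acetylide 6 (not isolated)
Conditions: n-BuLi, THF, −78 °C; Me3SiCH2OTf, −78 → 23 °C
Reagents that add atoms: (trimethylsilyl)methyl trifluoromethanesulfonate, C[Si](C)(C)COS(=O)(=O)C(F)(F)F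
Why: Acetylide alkylation with the silylmethyl triflate should install the propargylsilane that later terminates the cyclization.

Step 3
Reactants: 7 [(6E)-7,11-dimethyldodeca-6,10-dien-2-yn-1-yl]trimethylsilane
Product: 8 trimethyl{5-[(2S,3S)-3-{2-[(2S)-3,3-dimethyloxiran-2-yl]ethyl}-3-methyloxiran-2-yl]pent-2-yn-1-yl}silane
Conditions: L-fructose-derived Shi ketone (cat.), Oxone, K2CO3, Bu4NHSO4, Na2B4O7 buffer, MeCN/dimethoxymethane/H2O, 0 °C
Reagents that add atoms: Oxone (potassium peroxymonosulfate, KHSO5), [K+].[O-]S(=O)(=O)OO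
Why: Shi asymmetric epoxidation should epoxidize both trisubstituted alkenes from the same enantioface under catalyst control, setting the two future ring-fusion stereocentres (S,S) and the terminal (S)-epoxide, while the alkyne is inert.

Step 4
Reactants: 8 diepoxy propargylsilane
Product: 11 (3S,5aS,8aS)-6-ethenylidene-2,2,5a-trimethyloctahydro-2H-cyclopenta[b]oxepin-3-ol, via bicyclic epoxonium triflate 9 (not isolated), via trimethylsilyl ether 10 (not isolated)
Conditions: TMSOTf, 2,6-di-tert-butyl-4-methylpyridine, CH2Cl2, −78 °C; then K2CO3, MeOH, 23 °C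
Reagents that add atoms: none
Why: The silylated terminal epoxide should be opened at its tertiary carbon by the neighbouring epoxide oxygen (seven-membered ring), and the propargylsilane then attacks the tertiary epoxonium carbon anti in a 5-exo-tet SE2′ closure, so the trans ring fusion follows stereospecifically from the (S,S)-(E)-epoxide (epoxide-opening oxa-/carbacyclization cascade with propargylsilane termination, as used for steroid D rings).

Step 5
Reactants: 11 bicyclic allenyl alcohol
Product: 12 tert-butyldimethylsilyl ether of 11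
Conditions: TBSOTf, 2,6-lutidine, CH2Cl2, 0 °C
Reagents that add atoms: tert-butyldimethylsilyl trifluoromethanesulfonate, CC(C)(C)[Si](C)(C)OS(=O)(=O)C(F)(F)F
Why: Silyl triflate silylation of the hindered secondary alcohol should give an ether that survives the organometallic steps ahead.

Step 6
Reactants: 12 silyl-protected bicyclic allene
Product: 13 (3S,5aR,8aS)-3-[(tert-butyldimethylsilyl)oxy]-2,2,5a-trimethyloctahydro-6H-cyclopenta[b]oxepin-6-one
Conditions: O3, CH2Cl2, −78 °C; then Me2S, −78 → 23 °C
Reagents that add atoms: ozone, [O-][O+]=O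
Why: Ozonolysis should cleave both C=C bonds of the 1,1-disubstituted allene and leave the ring carbon as the cyclopentanone carbonyl next to the quaternary centre.

Step 7
Reactants: 13 bicyclic cyclopentanone
Product: 15 (3S,5aR,9aS)-3-[(tert-butyldimethylsilyl)oxy]-2,2,5a-trimethyloctahydro-1-benzoxepin-6(2H)-one, via silyl ketone 14 (not isolated)
Conditions: TMSCHN2, BF3·OEt2, CH2Cl2, −78 → −20 °C; then K2CO3, MeOH, 23 °C
Reagents that add atoms: (trimethylsilyl)diazomethane, C[Si](C)(C)C=[N+]=[N-]
Why: In this Lewis acid-promoted diazoalkane homologation (Tiffeneau–Demjanov type) the ring CH2 should migrate rather than the quaternary carbon, as in D-homoannulation of 17-oxo steroids, so the carbonyl stays next to the quaternary centre; the α-silyl ketone is protodesilylated on methanolysis.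

Step 8
Reactants: 15 bicyclic cyclohexanone
Product: 17 (3S,5aR,7S,9aS)-3-[(tert-butyldimethylsilyl)oxy]-2,2,5a,7-tetramethyloctahydro-1-benzoxepin-6(2H)-one, via lithium enolate 16 (not isolated)
Conditions: LDA (commercial solution), THF, −78 °C; MeI, −78 → 0 °C; then NaOMe (cat.), MeOH, 23 °C
Reagents that add atoms: iodomethane, CI
Why: Only one α-position is enolizable, so enolate methylation is regiospecific, and base equilibration should leave the new methyl equatorial, trans to the axial angular methyl.

Step 9
Reactants: 17 α-methyl ketone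
Product: 18 tert-butyldimethyl{[(3S,5aS,7S,9aS)-2,2,5a,7-tetramethyl-6-methylidenedecahydro-1-benzoxepin-3-yl]oxy}silane
Conditions: Ph3PCH3Br, KOt-Bu, toluene, 100 °C
Reagents that add atoms: methyltriphenylphosphonium bromide, C[P+](c1ccccc1)(c1ccccc1)c1ccccc1.[Br-]
Why: Wittig methylenation under the hot KOt-Bu/toluene conditions used for hindered ketones should give the alkene, with the α-methyl centre staying in its thermodynamic equatorial configuration.

Step 10
Reactants: 18 methylidene compound
Product: 19 spiro-epoxide of 18, (6S), oxirane oxygen axial on C6 and anti to the C5a methyl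
Conditions: mCPBA, NaHCO3, CH2Cl2, 0 °C
Reagents that add atoms: 3-chloroperoxybenzoic acid, OOC(=O)c1cccc(Cl)c1
Why: In this Prilezhaev epoxidation the peracid should attack the alkene face anti to the axial angular methyl on the adjacent quaternary carbon, which places the oxirane oxygen axial and so fixes the carbinol configuration.

Step 11
Reactants: 19 spiro-epoxide
Product: 20 (3S,5aR,6S,7S,9aS)-6-(but-3-en-1-yl)-3-[(tert-butyldimethylsilyl)oxy]-2,2,5a,7-tetramethyldecahydro-1-benzoxepin-6-ol
Conditions: allylmagnesium chloride, CuI (10 mol %), THF, −30 → 0 °C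
Reagents that add atoms: allylmagnesium chloride, C=CC[Mg]Cl
Why: Copper-catalysed SN2 opening at the oxirane CH2 does not touch the tertiary C–O bond, so the tertiary alcohol keeps the axial oxygen set in step 10 and the chain ends up equatorial.

Step 12
Reactants: 20 tertiary homoallylic alcohol
Product: 21 triethylsilyl ether of 20
Conditions: TESOTf, 2,6-lutidine, CH2Cl2, 0 → 23 °C
Reagents that add atoms: triethylsilyl trifluoromethanesulfonate, CC[Si](CC)(CC)OS(=O)(=O)C(F)(F)F
Why: Silyl triflate silylation masks the tertiary alcohol, which would otherwise trap the aldehyde of step 13 as a five-membered lactol.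

Step 13
Reactants: 21 silyl-protected butenyl compound
Product: 22 3-[(3S,5aR,6S,7S,9aS)-3-[(tert-butyldimethylsilyl)oxy]-2,2,5a,7-tetramethyl-6-[(triethylsilyl)oxy]decahydro-1-benzoxepin-6-yl]propanal
Conditions: O3, CH2Cl2, −78 °C; then Me2S, −78 → 23 °C
Reagents that add atoms: ozone, [O-][O+]=O
Why: Ozonolysis with reductive work-up should shorten the butenyl chain to the three-carbon aldehyde.

Step 14
Reactants: 22 aldehyde
Product: 23 gem-dibromide, the 6-(3,3-dibromopropyl) analogue of 22
Conditions: (PhO)3P, Br2, Et3N, CH2Cl2, −78 → 23 °C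
Reagents that add atoms: bromine, BrBr
Why: Deoxygenative gem-dibromination of the aldehyde by the phosphite–bromine adduct runs under buffered conditions that should leave the silyl ethers intact.

Step 15
Reactants: 23 right-half gem-dibromide; 13 bicyclic cyclopentanone
Product: 28 coupled ketone: 2-alkylcyclohexanone left ring (ring CH (S), alkyl equatorial) joined by CH2CH2 to the silyl-protected right half, via dibromoalkyllithium 24 (not isolated), via dibromo alkoxide 25 (not isolated), via oxido carbenoid 26 (not isolated), via lithium enolate 27 (not isolated)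
Conditions: 23, LiTMP (commercial solution), THF/Et2O, −105 °C; 13, −105 → −90 °C; n-BuLi, −95 → 0 °C; then MeOH, 23 °C
Reagents that add atoms: none
Why: LiTMP lithiates the CHBr2 carbon of 23, the carbenoid 24 adds to the only carbonyl group present (that of 13, from the face opposite the angular methyl), and bromine–lithium exchange on alkoxide 25 gives β-oxido carbenoid 26, whose electron-poor carbon accepts a 1,2-shift of a ring bond with loss of LiBr to leave enolate 27 of the six-membered ketone. The closest known reaction is the β-oxido carbenoid ring enlargement of cycloalkanones with dibromomethyllithium and its 1-alkyl congeners. No ring is closed by cyclization: the cyclohexanone arises from the cyclopentanone by one-carbon ring expansion, the C(=O)–C(quaternary) bond being exchanged for a bond from the quaternary carbon to the inserted CH with retention at the migrating centre. The one new stereocentre, the ring CH bearing the bridge, is set under thermodynamic control when the LiOMe formed on quenching equilibrates the α-position, which should favour the equatorial bridge with its hydrogen axial and anti to the axial angular methyl (the labdane-type arrangement). The step needs migration of the quaternary carbon rather than the ring CH2; this rearrangement is reported to favour shift of the more substituted α-carbon (the opposite of diazoalkane insertion, used in step 7), and the rotamer with C–Br antiperiplanar to the quaternary carbon is the less congested one. All hydroxyl groups are silyl ethers and there is no other electrophile in either partner.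

Step 16
Reactants: 28 coupled ketone
Product: 29 methylidene compound, exocyclic C=CH2 in place of the ketone of 28
Conditions: Ph3PCH3Br, KOt-Bu, THF, 23 → 60 °C
Reagents that add atoms: methyltriphenylphosphonium bromide, C[P+](c1ccccc1)(c1ccccc1)c1ccccc1.[Br-]
Why: Wittig methylenation is standard for labdane-type ring ketones of this substitution pattern, and the α-stereocentre is already in its stable configuration.

Step 17
Reactants: 29 tris-silyl ether
Product: 30 triol, two secondary oxepanols and the tertiary alcohol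
Conditions: TBAF, THF, 60 °C
Reagents that add atoms: none
Why: Fluoride-mediated desilylation should cleave the two secondary TBS ethers and the tertiary TES ether without touching the alkene.

Step 18
Reactants: 30 triol
Product: 31 target, CNP0218659.1
Conditions: Dess–Martin periodinane, NaHCO3, CH2Cl2, 23 °C
Reagents that add atoms: none
Why: Dess–Martin oxidation should convert both secondary oxepanols into the oxepan-3-ones while the tertiary alcohol and the 1,1-disubstituted alkene are inert, and no epimerizable centre flanks the new ketones.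

**Compound list**

1 | geranyl bromide, (2E)-1-bromo-3,7-dimethylocta-2,6-diene | CC(C)=CCC/C(C)=C/CBr | starting material
2 | trimethyl(prop-1-yn-1-yl)silane | CC#C[Si](C)(C)C | starting material
3 | [3-(trimethylsilyl)prop-2-yn-1-yl]lithium | [Li]CC#C[Si](C)(C)C | intermediate
4 | [(5E)-6,10-dimethylundeca-5,9-dien-1-yn-1-yl]trimethylsilane | C[Si](C)(C)C#CCC/C=C(\C)CCC=C(C)C | intermediate
5 | (5E)-6,10-dimethylundeca-5,9-dien-1-yne | C#CCC/C=C(\C)CCC=C(C)C | intermediate
6 | [(5E)-6,10-dimethylundeca-5,9-dien-1-yn-1-yl]lithium | [Li]C#CCC/C=C(\C)CCC=C(C)C | intermediate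
7 | [(6E)-7,11-dimethyldodeca-6,10-dien-2-yn-1-yl]trimethylsilane | C[Si](C)(C)CC#CCC/C=C(\C)CCC=C(C)C | intermediate
8 | trimethyl{5-[(2S,3S)-3-{2-[(2S)-3,3-dimethyloxiran-2-yl]ethyl}-3-methyloxiran-2-yl]pent-2-yn-1-yl}silane | CC1(C)O[C@H]1CC[C@]1(C)O[C@H]1CCC#CC[Si](C)(C)C | intermediate
9 | bicyclic epoxonium triflate (oxepane closed, O-silylated, oxonium oxygen bridging the former internal epoxide carbons) | C[Si](C)(C)CC#CCC[C@@H]1[O+]2C(C)(C)[C@@H](O[Si](C)(C)C)CC[C@@]12C.[O-]S(=O)(=O)C(F)(F)F | intermediate
10 | trimethylsilyl ether of 11 | C=C=C1CC[C@@H]2OC(C)(C)[C@@H](O[Si](C)(C)C)CC[C@@]12C | intermediate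
11 | (3S,5aS,8aS)-6-ethenylidene-2,2,5a-trimethyloctahydro-2H-cyclopenta[b]oxepin-3-ol (trans-fused) | C=C=C1CC[C@@H]2OC(C)(C)[C@@H](O)CC[C@@]12C | intermediate
12 | tert-butyldimethylsilyl ether of 11 | C=C=C1CC[C@@H]2OC(C)(C)[C@@H](O[Si](C)(C)C(C)(C)C)CC[C@@]12C | intermediate
13 | (3S,5aR,8aS)-3-[(tert-butyldimethylsilyl)oxy]-2,2,5a-trimethyloctahydro-6H-cyclopenta[b]oxepin-6-one | O=C1CC[C@@H]2OC(C)(C)[C@@H](O[Si](C)(C)C(C)(C)C)CC[C@@]12C | intermediate
14 | 7-(trimethylsilyl) derivative of 15 (C7 unassigned) | O=C1C([Si](C)(C)C)CC[C@@H]2OC(C)(C)[C@@H](O[Si](C)(C)C(C)(C)C)CC[C@]21C | intermediate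
15 | (3S,5aR,9aS)-3-[(tert-butyldimethylsilyl)oxy]-2,2,5a-trimethyloctahydro-1-benzoxepin-6(2H)-one | O=C1CCC[C@@H]2OC(C)(C)[C@@H](O[Si](C)(C)C(C)(C)C)CC[C@]21C | intermediate
16 | lithium enolate of 15 (C6=C7) | [Li]OC1=CCC[C@@H]2OC(C)(C)[C@@H](O[Si](C)(C)C(C)(C)C)CC[C@]21C | intermediate
17 | (3S,5aR,7S,9aS)-3-[(tert-butyldimethylsilyl)oxy]-2,2,5a,7-tetramethyloctahydro-1-benzoxepin-6(2H)-one | O=C1[C@@H](C)CC[C@@H]2OC(C)(C)[C@@H](O[Si](C)(C)C(C)(C)C)CC[C@]21C | intermediate
18 | tert-butyldimethyl{[(3S,5aS,7S,9aS)-2,2,5a,7-tetramethyl-6-methylidenedecahydro-1-benzoxepin-3-yl]oxy}silane | C=C1[C@@H](C)CC[C@@H]2OC(C)(C)[C@@H](O[Si](C)(C)C(C)(C)C)CC[C@]21C | intermediate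
19 | spiro-epoxide of 18, (6S), oxirane O axial on C6, anti to the C5a methyl | C1O[C@]12[C@@H](C)CC[C@@H]3OC(C)(C)[C@@H](O[Si](C)(C)C(C)(C)C)CC[C@]32C | intermediate
20 | (3S,5aR,6S,7S,9aS)-6-(but-3-en-1-yl)-3-[(tert-butyldimethylsilyl)oxy]-2,2,5a,7-tetramethyldecahydro-1-benzoxepin-6-ol | C=CCC[C@]1(O)[C@@H](C)CC[C@@H]2OC(C)(C)[C@@H](O[Si](C)(C)C(C)(C)C)CC[C@]21C | intermediate
21 | triethylsilyl ether of 20 | C=CCC[C@]1(O[Si](CC)(CC)CC)[C@@H](C)CC[C@@H]2OC(C)(C)[C@@H](O[Si](C)(C)C(C)(C)C)CC[C@]21C | intermediate
22 | 3-[(3S,5aR,6S,7S,9aS)-3-[(tert-butyldimethylsilyl)oxy]-2,2,5a,7-tetramethyl-6-[(triethylsilyl)oxy]decahydro-1-benzoxepin-6-yl]propanal | O=CCC[C@]1(O[Si](CC)(CC)CC)[C@@H](C)CC[C@@H]2OC(C)(C)[C@@H](O[Si](C)(C)C(C)(C)C)CC[C@]21C | intermediate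
23 | 6-(3,3-dibromopropyl) analogue of 22 (CHO replaced by CHBr2) | BrC(Br)CC[C@]1(O[Si](CC)(CC)CC)[C@@H](C)CC[C@@H]2OC(C)(C)[C@@H](O[Si](C)(C)C(C)(C)C)CC[C@]21C | intermediate
24 | 1,1-dibromoalkyllithium from 23 | [Li]C(Br)(Br)CC[C@]1(O[Si](CC)(CC)CC)[C@@H](C)CC[C@@H]2OC(C)(C)[C@@H](O[Si](C)(C)C(C)(C)C)CC[C@]21C | intermediate
25 | lithium alkoxide adduct of 24 and 13 (new C–C bond anti to the angular methyl) | [Li]O[C@]1(C(Br)(Br)CC[C@]2(O[Si](CC)(CC)CC)[C@@H](C)CC[C@@H]4OC(C)(C)[C@@H](O[Si](C)(C)C(C)(C)C)CC[C@]42C)CC[C@@H]3OC(C)(C)[C@@H](O[Si](C)(C)C(C)(C)C)CC[C@@]13C | intermediate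
26 | β-oxido carbenoid (C(Li)Br in place of CBr2 of 25) | [Li]O[C@]1(C([Li])(Br)CC[C@]2(O[Si](CC)(CC)CC)[C@@H](C)CC[C@@H]4OC(C)(C)[C@@H](O[Si](C)(C)C(C)(C)C)CC[C@]42C)CC[C@@H]3OC(C)(C)[C@@H](O[Si](C)(C)C(C)(C)C)CC[C@@]13C | intermediate
27 | lithium enolate of 28 (C=C towards the bridge-bearing ring carbon) | [Li]OC=1CC[C@@H]2OC(C)(C)[C@@H](O[Si](C)(C)C(C)(C)C)CC[C@@]2(C)C=1CC[C@]1(O[Si](CC)(CC)CC)[C@@H](C)CC[C@@H]2OC(C)(C)[C@@H](O[Si](C)(C)C(C)(C)C)CC[C@]21C | intermediate
28 | coupled ketone: left 1-benzoxepin-7-one unit (2-alkylcyclohexanone, ring CH (S), alkyl equatorial) linked by CH2CH2 to C6 of the right unit of 21 | O=C1CC[C@@H]2OC(C)(C)[C@@H](O[Si](C)(C)C(C)(C)C)CC[C@@]2(C)[C@@H]1CC[C@]1(O[Si](CC)(CC)CC)[C@@H](C)CC[C@@H]2OC(C)(C)[C@@H](O[Si](C)(C)C(C)(C)C)CC[C@]21C | intermediate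
29 | methylidene analogue of 28 (C=CH2 in place of C=O) | C=C1CC[C@@H]2OC(C)(C)[C@@H](O[Si](C)(C)C(C)(C)C)CC[C@@]2(C)[C@@H]1CC[C@]1(O[Si](CC)(CC)CC)[C@@H](C)CC[C@@H]2OC(C)(C)[C@@H](O[Si](C)(C)C(C)(C)C)CC[C@]21C | intermediate
30 | triol (both oxepan-3-ols (S), tertiary alcohol free) | C=C1CC[C@@H]2OC(C)(C)[C@@H](O)CC[C@@]2(C)[C@@H]1CC[C@]1(O)[C@@H](C)CC[C@@H]2OC(C)(C)[C@@H](O)CC[C@]21C | intermediate
31 | CNP0218659.1 | C=C1CC[C@@H]2OC(C)(C)C(=O)CC[C@@]2(C)[C@@H]1CC[C@]1(O)[C@@H](C)CC[C@@H]2OC(C)(C)C(=O)CC[C@]21C | target

**Step count and risks**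

Total step count: 18. Longest linear sequence: 18 steps (steps 1–18 from geranyl bromide; ketone 13 enters twice, in steps 7 and 15).

The three steps most likely to fail:

Step 15. The hindered, thermally labile dibromoalkyllithium may decompose by α-elimination, or simply enolize 13, before it adds. In the rearrangement, shift of the ring CH2 may also compete with shift of the quaternary carbon. The fallback separates bond formation from rearrangement and uses a stereospecific pinacol-type ring expansion of a diol monomesylate, the D-homoannulation known from 17-oxo steroids. It sets out from aldehyde 22 and ketone 13 and comes back at 28. Aldehyde 22 is reduced with NaBH4 to the primary alcohol F1, which is converted with I2, PPh3 and imidazole into the primary iodide F2 and then with PPh3 in hot MeCN into the phosphonium iodide F3. Its ylide (KHMDS, THF, reflux) should olefinate 13 to the (Z)-alkylidenecyclopentane F4, as non-stabilized ylides do with 17-oxo steroids. OsO4/NMO should add from the face away from the angular methyl to give the diol F5, whose secondary hydroxyl is mesylated (MsCl, Et3N) to the hydroxy mesylate F6. Et2AlCl in CH2Cl2 (−78 → 0 °C) should then ionize the mesylate with antiperiplanar migration of the quaternary carbon, the less congested reactive rotamer of this diastereomer. Inversion at the migration terminus gives the axial-alkyl epimeric ketone F7, which NaOMe in MeOH equilibrates to 28. The six-membered ring still arises by expansion of the cyclopentane.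

Step 4. The weakly nucleophilic propargylsilane may fail to intercept the epoxonium ion before it is lost by elimination or triflate capture, and silylation of the internal instead of the terminal epoxide would lead to carbocyclization without oxepane formation. The fallback uses a far more nucleophilic enol silyl ether terminator and reaches the ketone by deformylation instead of allene ozonolysis. It sets out from enyne 5 and comes back at ketone 13. Enyne 5 is epoxidized as in step 3 to the diepoxy alkyne F8. Anti-Markovnikov hydroboration–oxidation (dicyclohexylborane, then NaBO3) gives the diepoxy aldehyde F9, and KHMDS/TBSCl gives the enol silyl ether F10. TBSOTf with 2,6-di-tert-butyl-4-methylpyridine at −78 °C should run the same cascade with 5-exo closure onto the exocyclic enol ether; because the silyl triflate is regenerated from the enol ether, this gives the silyl-protected bicyclic aldehyde F11 directly. Copper-catalysed aerobic oxidative deformylation (Cu(OAc)2, 2,2′-bipyridine, DABCO, O2, DMF) then gives 13.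

Step 11. Substitution at the neopentyl-type oxirane CH2 may be slow, and the magnesium salts may instead promote rearrangement of the spiro-epoxide to a ring aldehyde. The fallback uses a small, non-Lewis-acidic sp-carbanion and unmasks the aldehyde by alkyne hydroboration instead of ozonolysis. It sets out from epoxide 19 and comes back at aldehyde 22. Lithium acetylide–ethylenediamine complex in DMSO, the reagent used to open steroid spiro-oxiranes, should give the homopropargylic alcohol F12. TESOTf/2,6-lutidine gives its triethylsilyl ether F13, and hydroboration with dicyclohexylborane followed by NaBO3 gives 22.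

Further compounds

F1 | step 15 | primary alcohol from 22 (CH2OH in place of CHO) | OCCC[C@]1(O[Si](CC)(CC)CC)[C@@H](C)CC[C@@H]2OC(C)(C)[C@@H](O[Si](C)(C)C(C)(C)C)CC[C@]21C
F2 | step 15 | primary iodide from F1 | ICCC[C@]1(O[Si](CC)(CC)CC)[C@@H](C)CC[C@@H]2OC(C)(C)[C@@H](O[Si](C)(C)C(C)(C)C)CC[C@]21C
F3 | step 15 | triphenylphosphonium iodide from F2 | [I-].c1ccccc1[P+](c1ccccc1)(c1ccccc1)CCC[C@]1(O[Si](CC)(CC)CC)[C@@H](C)CC[C@@H]2OC(C)(C)[C@@H](O[Si](C)(C)C(C)(C)C)CC[C@]21C
F4 | step 15 | (Z)-alkylidenecyclopentane from F3 and 13 (chain cis to the quaternary carbon) | C(\CC[C@]1(O[Si](CC)(CC)CC)[C@@H](C)CC[C@@H]2OC(C)(C)[C@@H](O[Si](C)(C)C(C)(C)C)CC[C@]21C)=C1/CC[C@@H]2OC(C)(C)[C@@H](O[Si](C)(C)C(C)(C)C)CC[C@@]12C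
F5 | step 15 | vicinal diol from F4 (tertiary ring OH anti to the angular methyl, secondary OH on the chain) | O[C@H](CC[C@]1(O[Si](CC)(CC)CC)[C@@H](C)CC[C@@H]2OC(C)(C)[C@@H](O[Si](C)(C)C(C)(C)C)CC[C@]21C)[C@]1(O)CC[C@@H]2OC(C)(C)[C@@H](O[Si](C)(C)C(C)(C)C)CC[C@@]12C
F6 | step 15 | secondary monomesylate of F5 | CS(=O)(=O)O[C@H](CC[C@]1(O[Si](CC)(CC)CC)[C@@H](C)CC[C@@H]2OC(C)(C)[C@@H](O[Si](C)(C)C(C)(C)C)CC[C@]21C)[C@]1(O)CC[C@@H]2OC(C)(C)[C@@H](O[Si](C)(C)C(C)(C)C)CC[C@@]12C
F7 | step 15 | epimer of 28 at the bridge-bearing ring CH (alkyl axial) | O=C1CC[C@@H]2OC(C)(C)[C@@H](O[Si](C)(C)C(C)(C)C)CC[C@@]2(C)[C@H]1CC[C@]1(O[Si](CC)(CC)CC)[C@@H](C)CC[C@@H]2OC(C)(C)[C@@H](O[Si](C)(C)C(C)(C)C)CC[C@]21C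
F8 | step 4 | (S,S,S)-diepoxide of enyne 5 | CC1(C)O[C@H]1CC[C@]1(C)O[C@H]1CCC#C
F9 | step 4 | diepoxy aldehyde from F8 | CC1(C)O[C@H]1CC[C@]1(C)O[C@H]1CCCC=O
F10 | step 4 | tert-butyldimethylsilyl enol ether of F9 (E/Z unassigned) | CC1(C)O[C@H]1CC[C@]1(C)O[C@H]1CCC=CO[Si](C)(C)C(C)(C)C
F11 | step 4 | 6-carbaldehyde analogue of 13 (CHO-bearing ring carbon unassigned) | O=CC1CC[C@@H]2OC(C)(C)[C@@H](O[Si](C)(C)C(C)(C)C)CC[C@@]12C
F12 | step 11 | 6-(prop-2-yn-1-yl) tertiary alcohol from 19 | C#CC[C@]1(O)[C@@H](C)CC[C@@H]2OC(C)(C)[C@@H](O[Si](C)(C)C(C)(C)C)CC[C@]21C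
F13 | step 11 | triethylsilyl ether of F12 | C#CC[C@]1(O[Si](CC)(CC)CC)[C@@H](C)CC[C@@H]2OC(C)(C)[C@@H](O[Si](C)(C)C(C)(C)C)CC[C@]21C
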